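(The data come from a simulation with constants of no real substance, noise included.)

I have no rate constants for this flask, only readings of target, so I build a stand-in from them.

| setting | north | east | south-east | north-west |
|---|---|---|---|---|
| substrate | 250 mM | 100 mM | 250 mM | 250 mM |
| reagent | 250 mM | 100 mM | 250 mM | 250 mM |
| free catalyst | 25.0 mM | 25.0 mM | 38.0 mM | 52.0 mM |
| time |  |  |  | 50 min |

| run | time / min | [target] / mM |
|---|---|---|
| north run | 2.0 | 32.0 |
| north run | 3.2 | 46.4 |
| north run | 5.0 | 67.1 |
| north run | 7.9 | 94.7 |
| north run | 13 | 126.8 |
| north run | 20 | 156.3 |
| north run | 32 | 185.3 |
| north run | 50 | 204.9 |
| east run | 2.0 | 8.9 |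
| east run | 3.2 | 12.9 |
| east run | 5.0 | 21.2 |
| east run | 7.9 | 30.0 |
| east run | 13 | 40.7 |
| east run | 20 | 51.4 |
| east run | 32 | 63.6 |
| east run | 50 | 72.7 |
| south-east run | 2.0 | 44.5 |
| south-east run | 3.2 | 65.9 |
| south-east run | 5.0 | 93.0 |
| south-east run | 7.9 | 124.1 |
| south-east run | 13 | 159.6 |
| south-east run | 20 | 184.8 |
| south-east run | 32 | 208.9 |
| south-east run | 50 | 222.6 |

(scatter of a reading: 0.8 mM)

1. apparent order in [free catalyst] of the starting rate, round the charge of the north run (the rate where two percent of its substrate have turned into target)
2. the east run starts with 150 mM less of substrate and of reagent than the north run, and with no target. Compared where both hold the same amount of substrate, once fifteen percent of what the east run was charged with has turned into target, is the east run faster, slower or alike (within a tenth)?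
3. target in the north-west run at 50 min, as a share of the substrate charged

- Overall: substrate + reagent -> target, with free catalyst as catalyst.
- Constant volume, constant temperature.
- The analysis sees a species whether free or bound.
- "The second partner" is reagent.
- An order is taken over about fifteen percent of the charge, up and down.

Substrate and reagent are charged equally and used one for one, so [S], the substrate present, is the charge minus the target made, and the reagent present, free or bound, equals it. For a rate proportional to both with a fixed constant, the reciprocal of [S] climbs in a straight line with time (the integrated second-order plot). The north run at 50 min has G = 18.2 M⁻¹, where G is the reciprocal of [S] minus the reciprocal of the charge, and the south-east run has G = 32.5 M⁻¹.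

The decision is whether to charge 52.0 mM of free catalyst and stop at 50 min, or stay with 38.0 mM, which made 89.0% of the charge by then. At 2.0 min the G of the two runs gives an order in catalyst of 0.929, close to first order. My first round therefore scales the north G with the catalyst, which gives 90.4%. But at 50 min the same two runs give an order of 1.39, higher than at 2.0 min. Putting that order back in, my second round gives G = 50.2 M⁻¹ and a yield of 92.6%, more than the south-east run made, so I charge the larger amount.

The climb of G per minute also answers the east question, since at equal [S] it compares rates directly. The east run passes the amount of substrate asked about between 2.0 min and 5.0 min, the north run between 20 min and 32 min. The east climb over the north climb is 1.43, so I say faster.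

The forecast gives 0.95, faster and 92.7%, and on the gap between the runs it says “North carries much more target, which points to inhibition or saturation.”

The flask gives 0.99, faster and 92.3%.

    free catalyst + substrate + reagent → target + free catalyst (53.58 M⁻² min⁻¹)
    free catalyst + reagent → spent catalyst + reagent (0.3876 M⁻¹ min⁻¹)
    free catalyst + reagent ⇌ idle catalyst-reagent complex, settled at all times (15.30 M⁻¹)

Read back, the north-west result is G = 48.2 M⁻¹, which is 2.65 times the north value for 2.08 times its catalyst. The east run is faster because free catalyst and reagent turn into spent catalyst (catalyst deactivation) over time, and the north run reaches that substrate later. Take that step away and the ratio falls from 1.4 to 1.0.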